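The constants used here were set for the occasion; the result is computed.

If you want the target in one of these flasks at its end, count how much free catalyst the starting material has met, and for how many minutes.

    starting material + free catalyst ⇌ catalyst intermediate A (K1 = 2.7 M⁻¹, k1 = 1.12 M⁻¹ min⁻¹, Ea1 = 61.0 kJ mol⁻¹, ΔH1 = −17.0 kJ mol⁻¹)
    catalyst intermediate A → free catalyst + target (k2 = 38.0 min⁻¹, Ea2 = 66.0 kJ mol⁻¹)
    second substrate + free catalyst ⇌ catalyst intermediate B (K3 = 0.99 M⁻¹, k3 = 13.0 M⁻¹ min⁻¹, Ea3 = 56.0 kJ mol⁻¹, ΔH3 = −33.0 kJ mol⁻¹)
    catalyst intermediate B → free catalyst + second product (k4 = 0.546 min⁻¹, Ea4 = 89.0 kJ mol⁻¹)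
    second substrate + protic impurity → quenched substrate (k5 = 4.77 M⁻¹ min⁻¹, Ea5 = 49.0 kJ mol⁻¹)
    precatalyst → free catalyst (k6 = 0.108 min⁻¹, Ea6 = 95.0 kJ mol⁻¹)
    (constants at 50 °C)

| setting | maple | ash | larch | alder |
|---|---|---|---|---|
| starting material | 1.5 M | 1.5 M | 1.5 M | 1.5 M |
| second substrate | 2.00 equiv | 2.00 equiv | 2.00 equiv | 2.00 equiv |
| protic impurity | 0.0300 M | 0.0300 M | 0.0300 M | 0.0300 M |
| precatalyst | 15 mol% | 15 mol% | 15 mol% | 15 mol% |
| time | 6.0 min | 6.0 min | 6.0 min | 6.0 min |
| remark | at 30 °C until 3.0 min, from then on at 70 °C |  |  |  |
| temperature |  | 50 °C | 70 °C | 30 °C |

- at 50 °C the constants are as listed, elsewhere as the activation energies and enthalpies make them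

- the flask with the highest amount of target, in percent of the starting material charged ("all alike" if they lie within 1.5 percentage points) (maple / ash / larch / alder / all alike)
- final target, as a percentage of the starting material charged, in maple
- final target, as a percentage of the starting material charged, in ash
- final target, as a percentage of the starting material charged, in larch
- final target, as a percentage of the starting material charged, in alder

Take the first two lines: at 50 °C catalyst intermediate A goes on to target at 38.0 min⁻¹ and falls back at 0.415 min⁻¹, so nearly all of what binds becomes target, and the binding, slower than the step to target even at the full charge of starting material, is the rate-limiting step. The starting material therefore decays pseudo-first-order, at the rate constant of binding times free catalyst, and the fraction left is the exponential of minus that product summed over time.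

But the next lines take catalyst away: second substrate holds it as catalyst intermediate B. In larch, at 70 °C, the ratio of bound to free with second substrate at its full charge is 1.39, which leaves a free share of 41.8% of the released catalyst. The protic impurity can take 1.00% of the second substrate, so in larch you may drop it.

The last line comes first in time, though: precatalyst opens at 0.0105 min⁻¹ in alder, 0.108 min⁻¹ in ash and 0.848 min⁻¹ in larch. Summing the released fraction over time gives the released minutes: 0.185 min in alder, 1.58 min in ash, about 1.91 min in the hot half of maple, and 4.83 min in larch. So I rank the flasks by released minutes, larch first, then maple, ash and alder.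

Now reckon larch, where the rate constant of binding is 4.21 M⁻¹ min⁻¹. The first round gives 1.91, hence 85.2% target. But catalyst intermediate B goes on at 3.76 min⁻¹, which on this reckoning uses 79.4% of the second substrate over the run, so the free share was set too low. Put the mean second substrate, 60.3% of charge, back in and go round again: the free share becomes 54.3% and the sum becomes 2.48. This is the exposure, the rate constant of binding times free catalyst summed over time, and it commits me to 91.6% target in larch.

The forecast names larch, with 57% in maple, 10% in ash, 0.14% in alder and 91% in larch, a little below mine, on the ground that “The precatalyst activation is the gate”.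

The simulation gives larch the most: 91.2% in larch, 57.0% in maple, 10.1% in ash and 0.159% in alder. At 6.00 min larch still holds 34.9% of its second substrate, with 32.5% of the catalyst as catalyst intermediate B. Read back, the target in larch means an exposure of 2.43 against my 2.48. Scaling 2.48 to ash by its rate constant of binding, released minutes and free share gives 0.104, so 9.85% target, and ash holds 10.1%.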